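(The earlier runs and the new flask come from a simulation from invented constants; the scatter is artificial.)

In a closed, stirred vessel kept at one temperature, starting material and second substrate meet free catalyst and target appears. The new flasks differ in temperature only, and the earlier runs also differ in c(free catalyst).

in all of them: starting material 0.064 M; second substrate 0.128 M

|  | free catalyst | temperature | remark | time |
|---|---|---|---|---|
| gamma | 0.32 mM | 76 °C | run made earlier |  |
| alpha | 0.48 mM | 101 °C | run made earlier |  |
| spring | 0.64 mM | 110 °C |  | 12 min |
| midnight | 0.64 mM | 65 °C |  | 12 min |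
| noon | 0.64 mM | 95 °C |  | 12 min |
| summer | 0.64 mM | 80 °C |  | 12 min |

| run | time / min | target / % | starting material / % |
|---|---|---|---|
| gamma | 5.00 | 0 | 100 |
| gamma | 8.00 | 2 | 96 |
| gamma | 10.0 | 1 | 101 |
| gamma | 15.0 | 3 | 97 |
| gamma | 25.0 | 5 | 91 |
| gamma | 40.0 | 8 | 93 |
| gamma | 60.0 | 12 | 88 |
| alpha | 2.50 | 4 | 94 |
| alpha | 5.00 | 8 | 89 |
| alpha | 8.00 | 13 | 83 |
| alpha | 10.0 | 14 | 81 |
| alpha | 12.0 | 19 | 82 |
| alpha | 15.0 | 20 | 73 |
| alpha | 20.0 | 23 | 67 |

(readings scatter by 1.5 percentage points)



* which flask leads in amount of target, in percent of the starting material charged ("all alike" within 1.5 percentage points) (spring / midnight / noon / summer / all alike)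
* how much target is there at the end, in percent of the starting material charged: spring
* how much target is there at the end, in percent of the starting material charged: midnight
* how much target is there at the end, in percent of the starting material charged: noon
* how much target is there at the end, in percent of the starting material charged: summer

Both parties to this dispute start from the same logarithm. Taking the pace as proportional to c(free catalyst), they divide the target made by time and by catalyst to get a specific rate, which is 6.25 M⁻¹ min⁻¹ for gamma at its last reading and 33.9 M⁻¹ min⁻¹ for alpha at 8.00 min. Alpha is therefore ahead by 0.734 decades over 25.0 K, and this gives the decade span, the temperature step that buys one decade of specific rate, of 34.1 K.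

Moving alpha's specific rate along this span, and multiplying by c(free catalyst) and time, gives each flask a straight line value: 47.8 % for spring, 17.3 % for noon, 6.29 % for summer and 2.28 % for midnight.

The quarrel is over the bend. My own view is that it follows how far a flask has gone: alpha reads 19 % at 12.0 min against a line of 19.5 %, but 23 % at 20.0 min against 32.5 %, a kept share of 0.708. So I keep noon and the colder flasks on their lines, which end lower than alpha's line at 12.0 min, while I give spring, whose line ends higher than alpha's at 20.0 min, that share as an estimate, which puts it at 33.8 %, the figure I commit to.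

The other party says the bend follows heat, since gamma's last target and starting material, 12 % and 88 %, fill the charge, whereas alpha's 23 % and 67 % fall short of it.

That second view is the forecast's, which puts spring first at 26 %, lower than my figure, with 15.5 % for noon, 6.5 % for summer and 2.2 % for midnight, on the ground: “This probably worsens steeply with temperature”.

The simulation puts spring first at 32.3 %, with noon at 14.5 %, summer at 5.31 % and midnight at 1.56 %.

    target + free catalyst ⇌ isomer of the product + free catalyst, rate k1*[free catalyst]*[target] forward; the back reaction follows from the equilibrium constant (K = 0.760, k = 387 M⁻¹ min⁻¹, Ea = 48.0 kJ mol⁻¹, ΔH = −28.0 kJ mol⁻¹)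
    2 catalyst intermediate A ⇌ resting dimer, settled at all times (K = 2100 M⁻¹, ΔH = 2.00 kJ mol⁻¹)
    starting material + free catalyst ⇌ catalyst intermediate A (K = 22.1 M⁻¹, k = 661 M⁻¹ min⁻¹, Ea = 40.0 kJ mol⁻¹, ΔH = −28.0 kJ mol⁻¹)
    catalyst intermediate A → free catalyst + target (k = 14.0 min⁻¹, Ea = 90.0 kJ mol⁻¹)
    second substrate + free catalyst ⇌ catalyst intermediate B (K = 8.30 M⁻¹, k = 2240 M⁻¹ min⁻¹, Ea = 39.0 kJ mol⁻¹, ΔH = 16.0 kJ mol⁻¹)
    catalyst intermediate B → free catalyst + second product (k = 99.0 min⁻¹, Ea = 101 kJ mol⁻¹)
    (constants at 110 °C)

At 12 min spring still makes target twice as fast as it uses it up, each step taken net. Carried upward from summer's 5.31 % by the decade span, the reckoning gives 14.6 % for noon, which holds 14.5 %, and 40.3 % for spring, which holds 32.3 %.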